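The cyclohexenone ring is cut at C5–C6 and at C2=C3. Its pattern, a 2-substituted cyclohex-2-enone (C1 ketone, C2=C3) with the chain-bearing stereocentre C5 β to the carbonyl, is what a keto diester (C6, C1, C2 and the acetate arm) and an enal (C3, C4, C5 and the polyene) give on amine-catalysed Michael addition and aldol condensation. In the same flask, between these two events, the open-chain aldehyde is aminoxylated at C4 under catalyst control, so the ring closes with the oxygen already cis to the chain. The precursors are a skipped (2E,5E)-polyenal and allyl methyl 3-oxoadipate; deallylative decarboxylation and N–O cleavage finish.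

Key step: step 7

Remarks: ring atoms are numbered C1 (ketone) to C6 and C1′ is the first chain carbon. "Geranylgeranyl" means (2E,6E,10E)-3,7,11,15-tetramethylhexadeca-2,6,10,14-tetraen-1-yl. The ester-bearing carbon C6 of 12–16 is epimerisable and is drawn without configuration. The target has O-4 and the chain cis, (4R,5R) in ring numbering.
Assumption: the CuSO4-catalysed N–O cleavage is taken as the redox-neutral process 2 ArNH–OR → 2 ROH + ArN=NAr.

Step 1
Reactants: 1 (2E,6E,10E)-geranylgeraniol
Product: 2 (2E,6E,10E)-geranylgeranyl bromide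
Conditions: PBr3 (0.4 equiv), Et2O, −10 → 0 °C; used crude
Reagents that add atoms: phosphorus tribromide, BrP(Br)Br
Why: SN2-type bromination of a primary allylic alcohol through its phosphite ester at low temperature should leave the E-trisubstituted alkenes in place and avoid allylic transposition.

Step 2
Reactants: 2 geranylgeranyl bromide; 3 propargyl alcohol
Product: 4 (5E,9E,13E)-6,10,14,18-tetramethylnonadeca-5,9,13,17-tetraen-2-yn-1-ol
Conditions: CuI (10 mol%), nBu4NBr (10 mol%), K2CO3 (1.5 equiv), DMF, rt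
Reagents that add atoms: none
Why: Copper-catalysed allylation of a terminal alkyne (copper acetylide, SN2 at the unhindered CH2 of the allylic bromide) should give the skipped enyne without touching alkene geometry, and the free hydroxyl is tolerated.

Step 3
Reactants: 4 skipped enynol
Product: 5 (2E,5E,9E,13E)-6,10,14,18-tetramethylnonadeca-2,5,9,13,17-pentaen-1-ol
Conditions: NaAlH2(OCH2CH2OCH3)2, THF, 0 °C → rt; aq. potassium sodium tartrate
Reagents that add atoms: none
Why: Hydroxyl-directed trans-hydroalumination of the propargylic alcohol and protonolysis of the cyclic alkenylalanate should give only the E-allylic alcohol, while the isolated alkenes do not react with the hydride.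

Step 4
Reactants: 5 skipped dienol
Product: 6 (2E,5E,9E,13E)-6,10,14,18-tetramethylnonadeca-2,5,9,13,17-pentaenal
Conditions: MnO2 (activated, excess), CH2Cl2, rt; used promptly
Reagents that add atoms: none
Why: Chemoselective MnO2 oxidation of the allylic alcohol under neutral conditions should give the E-enal without moving the skipped C5=C6 alkene into conjugation.

Step 5
Reactants: 7 Meldrum's acid; 8 methyl 4-chloro-4-oxobutanoate
Product: 9 methyl 4-(2,2-dimethyl-4,6-dioxo-1,3-dioxan-5-ylidene)-4-hydroxybutanoate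
Conditions: pyridine (2 equiv), CH2Cl2, 0 °C → rt; dilute HCl wash
Reagents that add atoms: none
Why: C-Acylation of Meldrum's acid by the acid chloride with pyridine as base should give the enolic acyl Meldrum's acid, the methyl ester being inert.

Step 6
Reactants: 9 acyl Meldrum's acid; 10 allyl alcohol
Product: 11 1-allyl 6-methyl 3-oxohexanedioate
Conditions: allyl alcohol (2 equiv), toluene, 100 °C
Reagents that add atoms: none
Why: Thermolysis of the acyl Meldrum's acid expels acetone and CO2 to an acylketene that allyl alcohol traps as the β-keto ester (acyl Meldrum's acid alcoholysis).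

Step 7
Reactants: 6 skipped polyenal; 11 keto diester
Product: 15 allyl (5R,6R)-5-(anilinooxy)-6-geranylgeranyl-3-(2-methoxy-2-oxoethyl)-2-oxocyclohex-3-ene-1-carboxylate, via Michael adduct 12 (not isolated), via aminoxy aldehyde 13 (not isolated), via aldol 14 (not isolated)
Conditions: (a) (R)-2-{bis[3,5-bis(trifluoromethyl)phenyl](trimethylsilyloxy)methyl}pyrrolidine (10 mol%), PhCO2H (10 mol%), 11 (1.05 equiv), CHCl3, 0 °C; (b) L-proline (20 mol%), PhNO (1.1 equiv, slow addition), 0 °C; (c) TsOH·H2O (0.5 equiv), rt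
Reagents that add atoms: nitrosobenzene, O=Nc1ccccc1
Why: Amine and enal 6 form an E-iminium ion, and the enol of 11 adds through its doubly activated C6 to C5 on the face away from the diaryl(silyloxy)methyl group (iminium-catalysed Michael addition of a β-keto ester to an enal), which by the usual shielding model should make the (R)-amine deliver the C5 configuration of the target. After hydrolysis L-proline turns the free aldehyde of 12 into its enamine and its carboxylic acid steers nitrosobenzene, through oxygen, to C4 (proline-catalysed α-aminoxylation, as in one-pot pairings of an iminium catalyst with proline), so C4 is set by the proline and should come out R, cis to the chain in the ring. Acid at room temperature then drives the aldol of the C2 methylene onto the C3 aldehyde (6-enolendo-exo-trig) and the dehydration to C2=C3, the known closure of such Michael adducts to cyclohexenones; C6 would close a four-membered ring and the ester α-carbon of the arm a seven-membered one. The step needs conjugate addition to outrun γ-deprotonation of the skipped dienal at C1′ (trienamine), for which the high C–H acidity of 11, the low temperature and the absence of base speak, and it needs aminoxylation at C4 and not at C6, which is tertiary by then while only the aldehyde can form an enamine. C6 remains epimerisable and is cleared in step 8.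

Step 8
Reactants: 15 annulated keto diester
Product: 17 methyl 2-[(3R,4R)-3-(anilinooxy)-4-geranylgeranyl-6-oxocyclohex-1-en-1-yl]acetate, via keto acid 16 (not isolated)
Conditions: Pd(PPh3)4 (5 mol%), morpholine (3 equiv), THF, rt
Reagents that add atoms: none
Why: Zerovalent palladium ionises only the allyl ester and morpholine takes up the allyl group (Tsuji–Trost deallylation), after which the β-keto acid decarboxylates at room temperature in a weakly basic medium that should not disturb C4 or C5.

Step 9
Reactants: 17 aminoxy enone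
Product: 18 methyl 2-[(3R,4R)-4-geranylgeranyl-3-hydroxy-6-oxocyclohex-1-en-1-yl]acetate
Conditions: CuSO4·5H2O (30 mol%), MeOH, 0 °C → rt
Reagents that add atoms: none
Why: CuSO4-catalysed scission of the N–O bond of the anilinooxy group in methanol, the usual unmasking of O-nitroso aldol products, is neutral and leaves the C4–O bond intact, so the cis alcohol should be released without epimerisation while enone, ester and polyene survive.

Compound list
1 | (2E,6E,10E)-geranylgeraniol | CC(C)=CCC/C(C)=C/CC/C(C)=C/CC/C(C)=C/CO | starting material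
2 | (2E,6E,10E)-geranylgeranyl bromide | CC(C)=CCC/C(C)=C/CC/C(C)=C/CC/C(C)=C/CBr | intermediate
3 | propargyl alcohol | C#CCO | starting material
4 | (5E,9E,13E)-6,10,14,18-tetramethylnonadeca-5,9,13,17-tetraen-2-yn-1-ol | OCC#CC/C=C(\C)CC/C=C(\C)CC/C=C(\C)CCC=C(C)C | intermediate
5 | (2E,5E,9E,13E)-6,10,14,18-tetramethylnonadeca-2,5,9,13,17-pentaen-1-ol | OC/C=C/C/C=C(\C)CC/C=C(\C)CC/C=C(\C)CCC=C(C)C | intermediate
6 | (2E,5E,9E,13E)-6,10,14,18-tetramethylnonadeca-2,5,9,13,17-pentaenal | O=C/C=C/C/C=C(\C)CC/C=C(\C)CC/C=C(\C)CCC=C(C)C | intermediate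
7 | Meldrum's acid | CC1(C)OC(=O)CC(=O)O1 | starting material
8 | methyl 4-chloro-4-oxobutanoate | COC(=O)CCC(Cl)=O | starting material
9 | methyl 4-(2,2-dimethyl-4,6-dioxo-1,3-dioxan-5-ylidene)-4-hydroxybutanoate | COC(=O)CCC(O)=C1C(=O)OC(C)(C)OC1=O | intermediate
10 | allyl alcohol | C=CCO | starting material
11 | 1-allyl 6-methyl 3-oxohexanedioate | COC(=O)CCC(=O)CC(=O)OCC=C | intermediate
12 | 1-allyl 6-methyl 2-[(3S,5E,9E,13E)-6,10,14,18-tetramethyl-1-oxononadeca-5,9,13,17-tetraen-3-yl]-3-oxohexanedioate (open form of the Michael adduct) | COC(=O)CCC(=O)C(C(=O)OCC=C)[C@H](CC=O)C/C=C(\C)CC/C=C(\C)CC/C=C(\C)CCC=C(C)C | intermediate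
13 | 1-allyl 6-methyl 2-[(2R,3R,5E,9E,13E)-2-(anilinooxy)-6,10,14,18-tetramethyl-1-oxononadeca-5,9,13,17-tetraen-3-yl]-3-oxohexanedioate | COC(=O)CCC(=O)C(C(=O)OCC=C)[C@H]([C@@H](ONc1ccccc1)C=O)C/C=C(\C)CC/C=C(\C)CC/C=C(\C)CCC=C(C)C | intermediate
14 | allyl (5R,6R)-5-(anilinooxy)-6-geranylgeranyl-4-hydroxy-3-(2-methoxy-2-oxoethyl)-2-oxocyclohexane-1-carboxylate (C1, C3, C4 undefined) | COC(=O)CC1C(O)[C@H](ONc2ccccc2)[C@H](C/C=C(\C)CC/C=C(\C)CC/C=C(\C)CCC=C(C)C)C(C(=O)OCC=C)C1=O | intermediate
15 | allyl (5R,6R)-5-(anilinooxy)-6-geranylgeranyl-3-(2-methoxy-2-oxoethyl)-2-oxocyclohex-3-ene-1-carboxylate (C1 epimers) | COC(=O)CC1=C[C@H](ONc2ccccc2)[C@H](C/C=C(\C)CC/C=C(\C)CC/C=C(\C)CCC=C(C)C)C(C(=O)OCC=C)C1=O | intermediate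
16 | (5R,6R)-5-(anilinooxy)-6-geranylgeranyl-3-(2-methoxy-2-oxoethyl)-2-oxocyclohex-3-ene-1-carboxylic acid | COC(=O)CC1=C[C@H](ONc2ccccc2)[C@H](C/C=C(\C)CC/C=C(\C)CC/C=C(\C)CCC=C(C)C)C(C(O)=O)C1=O | intermediate
17 | methyl 2-[(3R,4R)-3-(anilinooxy)-4-geranylgeranyl-6-oxocyclohex-1-en-1-yl]acetate | COC(=O)CC1=C[C@H](ONc2ccccc2)[C@H](C/C=C(\C)CC/C=C(\C)CC/C=C(\C)CCC=C(C)C)CC1=O | intermediate
18 | methyl 2-[(3R,4R)-4-geranylgeranyl-3-hydroxy-6-oxocyclohex-1-en-1-yl]acetate (CNP0274044.1) | COC(=O)CC1=C[C@H](O)[C@H](C/C=C(\C)CC/C=C(\C)CC/C=C(\C)CCC=C(C)C)CC1=O | target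

Total step count: 9. Longest linear sequence: 7 steps (1, 2, 3, 4, 7, 8, 9).

Steps most likely to fail

Step 7. What may go wrong: loss of control in the aminoxylation stage. Nitrosobenzene may be drawn off by the keto ester C–H or by N-attack through the first amine, the aldol may close before the aldehyde is oxygenated, or the two amines may act in a mismatched sense so that the cis selectivity at C4 erodes. The fallback puts the oxygen on after the ring is made. It sets out from 6 and 11, run as in step 7 without stage (b), which should give allyl (6S)-6-geranylgeranyl-3-(2-methoxy-2-oxoethyl)-2-oxocyclohex-3-ene-1-carboxylate F1. Pd(PPh3)4 and morpholine then give methyl 2-[(4S)-4-geranylgeranyl-6-oxocyclohex-1-en-1-yl]acetate F2. Thermodynamic silylation (TBSOTf, Et3N, CH2Cl2) gives the linear silyl dienol ether methyl 2-[(4R)-2-(tert-butyldimethylsilyloxy)-4-geranylgeranylcyclohexa-1,5-dien-1-yl]acetate F3. Nitrosobenzene attacks C4 through oxygen on the face away from the chain (vinylogous O-nitroso aldol) to give methyl 2-[(3S,4R)-3-(anilinooxy)-4-geranylgeranyl-6-oxocyclohex-1-en-1-yl]acetate F4. CuSO4·5H2O in MeOH gives the trans alcohol methyl 2-[(3S,4R)-4-geranylgeranyl-3-hydroxy-6-oxocyclohex-1-en-1-yl]acetate F5. Mitsunobu inversion with chloroacetic acid (PPh3, DIAD) gives methyl 2-[(3R,4R)-3-(chloroacetoxy)-4-geranylgeranyl-6-oxocyclohex-1-en-1-yl]acetate F6, and NaHCO3 in MeOH removes the chloroacetate, coming back to the route at 18.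

Step 9. What may go wrong: the copper-mediated N–O scission is slow on the hindered secondary aminoxy group, and the freed γ-hydroxy enone lingers with the Lewis acid and loses water towards the phenol (aromatisation). The fallback carries the oxygen as a silyl ether, so that the last operation is a fast fluoride desilylation. It sets out from 15. Zn and AcOH cleave the N–O bond to allyl (5R,6R)-6-geranylgeranyl-5-hydroxy-3-(2-methoxy-2-oxoethyl)-2-oxocyclohex-3-ene-1-carboxylate F7. TESCl and imidazole give allyl (5R,6R)-6-geranylgeranyl-3-(2-methoxy-2-oxoethyl)-2-oxo-5-(triethylsilyloxy)cyclohex-3-ene-1-carboxylate F8. Pd(PPh3)4 and morpholine give methyl 2-[(3R,4R)-4-geranylgeranyl-6-oxo-3-(triethylsilyloxy)cyclohex-1-en-1-yl]acetate F9, and HF·pyridine buffered with pyridine in THF at 0 °C comes back to the route at 18.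

Step 2. What may go wrong: SN2′ attack of the copper acetylide at the tertiary end of the allyl system, giving the branched isomer (loss of regiocontrol). The fallback replaces alkyne allylation by an sp3–sp2 coupling. It sets out from 2 and 3. Radical hydrostannylation of 3 (Bu3SnH, AIBN) gives (E)-3-(tributylstannyl)prop-2-en-1-ol F10, and Stille coupling of F10 with 2 (Pd2(dba)3, tri(2-furyl)phosphine, THF) gives the dienol directly, coming back to the route at 5 and making step 3 unnecessary.

Further compounds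
F1 | step 7 | allyl (6S)-6-geranylgeranyl-3-(2-methoxy-2-oxoethyl)-2-oxocyclohex-3-ene-1-carboxylate | COC(=O)CC1=CC[C@H](C/C=C(\C)CC/C=C(\C)CC/C=C(\C)CCC=C(C)C)C(C(=O)OCC=C)C1=O
F2 | step 7 | methyl 2-[(4S)-4-geranylgeranyl-6-oxocyclohex-1-en-1-yl]acetate | COC(=O)CC1=CC[C@H](C/C=C(\C)CC/C=C(\C)CC/C=C(\C)CCC=C(C)C)CC1=O
F3 | step 7 | methyl 2-[(4R)-2-(tert-butyldimethylsilyloxy)-4-geranylgeranylcyclohexa-1,5-dien-1-yl]acetate | COC(=O)CC1=C(O[Si](C)(C)C(C)(C)C)C[C@@H](C/C=C(\C)CC/C=C(\C)CC/C=C(\C)CCC=C(C)C)C=C1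
F4 | step 7 | methyl 2-[(3S,4R)-3-(anilinooxy)-4-geranylgeranyl-6-oxocyclohex-1-en-1-yl]acetate | COC(=O)CC1=C[C@@H](ONc2ccccc2)[C@H](C/C=C(\C)CC/C=C(\C)CC/C=C(\C)CCC=C(C)C)CC1=O
F5 | step 7 | methyl 2-[(3S,4R)-4-geranylgeranyl-3-hydroxy-6-oxocyclohex-1-en-1-yl]acetate | COC(=O)CC1=C[C@@H](O)[C@H](C/C=C(\C)CC/C=C(\C)CC/C=C(\C)CCC=C(C)C)CC1=O
F6 | step 7 | methyl 2-[(3R,4R)-3-(chloroacetoxy)-4-geranylgeranyl-6-oxocyclohex-1-en-1-yl]acetate | COC(=O)CC1=C[C@H](OC(=O)CCl)[C@H](C/C=C(\C)CC/C=C(\C)CC/C=C(\C)CCC=C(C)C)CC1=O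
F7 | step 9 | allyl (5R,6R)-6-geranylgeranyl-5-hydroxy-3-(2-methoxy-2-oxoethyl)-2-oxocyclohex-3-ene-1-carboxylate | COC(=O)CC1=C[C@H](O)[C@H](C/C=C(\C)CC/C=C(\C)CC/C=C(\C)CCC=C(C)C)C(C(=O)OCC=C)C1=O
F8 | step 9 | allyl (5R,6R)-6-geranylgeranyl-3-(2-methoxy-2-oxoethyl)-2-oxo-5-(triethylsilyloxy)cyclohex-3-ene-1-carboxylate | COC(=O)CC1=C[C@H](O[Si](CC)(CC)CC)[C@H](C/C=C(\C)CC/C=C(\C)CC/C=C(\C)CCC=C(C)C)C(C(=O)OCC=C)C1=O
F9 | step 9 | methyl 2-[(3R,4R)-4-geranylgeranyl-6-oxo-3-(triethylsilyloxy)cyclohex-1-en-1-yl]acetate | COC(=O)CC1=C[C@H](O[Si](CC)(CC)CC)[C@H](C/C=C(\C)CC/C=C(\C)CC/C=C(\C)CCC=C(C)C)CC1=O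
F10 | step 2 | (E)-3-(tributylstannyl)prop-2-en-1-ol | CCCC[Sn](CCCC)(CCCC)/C=C/CO
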